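## Retrosynthetic overview
1. Enal side chain: the C=C is cut last (Wittig two-carbon homologation of a 6-carbaldehyde).
2. The dioxane ring is the only ring built, since both benzene rings are bought. Cut C3–O4 (benzylic alkyl C–O, phenoxide opens an epoxide) and O1–C8a (aryl C–O, intramolecular SNAr at a C–F para to CHO). Both bonds are made in one flask.
3. Fragments: a (2S,3S)-3-arylglycidol and 4-fluoro-3-hydroxybenzaldehyde. The OH/F pattern of the aldehyde fixes which oxygen ends on which carbon.
4. Stereocentres: C2 is the epoxide C–O centre from a Katsuki–Sharpless epoxidation and is never broken. C3 is equilibrated to trans through a p-quinone methide once the phenol is unmasked.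
5. The glycidol comes from O-silyl sinapyl alcohol, which comes from sinapic acid.

Assumption: a two-stage operation carried through without isolating the intermediate counts as one step; positions follow 1,4-benzodioxine numbering (O1, C2 = CH2OH carbon, C3 = aryl carbon, O4, CHO/enal at C6).

## Route

Step 1
Reactants: 1 sinapic acid, (E)-3-(4-hydroxy-3,5-dimethoxyphenyl)prop-2-enoic acid
Product: 3 (E)-3-{4-[(tert-butyldimethylsilyl)oxy]-3,5-dimethoxyphenyl}prop-2-en-1-ol, via bis-silyl sinapate 2 (not isolated)
Conditions: TBSCl (2.2 equiv), Et3N (2.4 equiv), DMAP (5 mol %), THF, 0 °C to rt; filter under N2; then i-Bu2AlH (3.5 equiv, 1 M in toluene), −78 to 0 °C; aq. potassium sodium tartrate (KNaC4H4O6)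
Reagents that add atoms: tert-butyldimethylsilyl chloride (TBSCl), CC(C)(C)[Si](C)(C)Cl
Why: Silylation of both acidic OH groups masks the phenol and turns the acid into a labile silyl ester, which i-Bu2AlH reduces in the 1,2-sense to the allylic alcohol (ester-to-alcohol hydride reduction), leaving the E-alkene and the hindered aryl silyl ether untouched; no stereocentre is formed.

Step 2
Reactants: 3 (E)-3-{4-[(tert-butyldimethylsilyl)oxy]-3,5-dimethoxyphenyl}prop-2-en-1-ol
Product: 4 [(2S,3S)-3-{4-[(tert-butyldimethylsilyl)oxy]-3,5-dimethoxyphenyl}oxiran-2-yl]methanol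
Conditions: Ti(OiPr)4 (10 mol %), (+)-diisopropyl (2R,3R)-tartrate (12 mol %), t-BuOOH (2.0 equiv, in decane), 4 Å molecular sieves, CH2Cl2, −25 °C; triethanolamine quench; Et3N-washed SiO2
Reagents that add atoms: tert-butyl hydroperoxide, CC(C)(C)OO
Why: Katsuki–Sharpless asymmetric epoxidation, in which the allylic alkoxide and t-BuOOH bind to the titanium–(+)-tartrate complex and oxygen goes to the face that gives the (2S,3S)-epoxide, as for (E)-cinnamyl alcohol (typically >95% ee); this sets the C–O stereocentre that becomes C2 of the target, and the 4-silyloxy group, twisted out of conjugation by its two methoxy neighbours, keeps the benzylic epoxide isolable.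

Step 3
Reactants: 4 [(2S,3S)-3-{4-[(tert-butyldimethylsilyl)oxy]-3,5-dimethoxyphenyl}oxiran-2-yl]methanol; 5 4-fluoro-3-hydroxybenzaldehyde
Product: 10 (2S,3S)-3-(4-hydroxy-3,5-dimethoxyphenyl)-2-(hydroxymethyl)-2,3-dihydro-1,4-benzodioxine-6-carbaldehyde, via ring-opened alkoxide 6 (not isolated), via cis silyl ether 7 (not isolated), via cis phenolate 8 (not isolated), via quinone methide 9 (not isolated)
Conditions: 5 (1.05 equiv), KOt-Bu (1.05 equiv), DMSO, rt, 10 min; add 4 (0.2 M), 50 °C, 3 h; then 75 °C, 4 h, N2 sweep; AcOH (1.1 equiv), rt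
Reagents that add atoms: none
Why: Proposed new method: an anionic relay annulation in which each event releases the reagent for the next: the pre-formed potassium phenoxide of 5 opens the epoxide of 4 at the benzylic carbon by SN2 (inversion, as in known phenoxide openings of 3-arylglycidols); the strain-released C2 alkoxide 6, formed when no acidic phenol is left to quench it, attacks the C–F carbon para to CHO in a six-membered intramolecular SNAr (the C2–O bond is untouched, so the Sharpless centre is retained) to give cis 7; the expelled fluoride strips the aryl silyl ether as TBSF; the freed syringyl phenolate 8 reversibly expels the O4 aryloxide to the p-quinone methide 9 and re-closes by oxa-1,6-addition until the diequatorial trans isomer 10 dominates (expected ≥9:1), which sets C3 under thermodynamic control from C2; the closest known reaction types are the copper-catalysed tandem epoxide opening/O-arylation of o-halophenols, fluoride-triggered silyl ether SNAr chemistry and the alkaline quinone-methide cleavage of phenolic benzyl aryl ethers, but their merger into one metal-free, stereo-editing annulation of a 2,3-epoxy alcohol has not been described.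

Step 4
Reactants: 10 (2S,3S)-3-(4-hydroxy-3,5-dimethoxyphenyl)-2-(hydroxymethyl)-2,3-dihydro-1,4-benzodioxine-6-carbaldehyde
Product: 11 (E)-3-[(2S,3S)-3-(4-hydroxy-3,5-dimethoxyphenyl)-2-(hydroxymethyl)-2,3-dihydro-1,4-benzodioxin-6-yl]prop-2-enal
Conditions: Ph3P=CHCHO (1.2 equiv), THF/toluene 1:1, 80 °C, 12 h
Reagents that add atoms: (triphenylphosphoranylidene)acetaldehyde, O=CC=P(c1ccccc1)(c1ccccc1)c1ccccc1
Why: Wittig olefination with the stabilised formyl ylide gives the E-enal selectively on this dialkoxybenzaldehyde, tolerates the free phenol and primary alcohol (neither is acidic enough to protonate the ylide) and touches neither stereocentre.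

## Compound list
1 | sinapic acid, (E)-3-(4-hydroxy-3,5-dimethoxyphenyl)prop-2-enoic acid | COc1cc(/C=C/C(=O)O)cc(OC)c1O | starting material
2 | tert-butyldimethylsilyl (E)-3-{4-[(tert-butyldimethylsilyl)oxy]-3,5-dimethoxyphenyl}prop-2-enoate | COc1cc(/C=C/C(=O)O[Si](C)(C)C(C)(C)C)cc(OC)c1O[Si](C)(C)C(C)(C)C | intermediate
3 | (E)-3-{4-[(tert-butyldimethylsilyl)oxy]-3,5-dimethoxyphenyl}prop-2-en-1-ol | COc1cc(/C=C/CO)cc(OC)c1O[Si](C)(C)C(C)(C)C | intermediate
4 | [(2S,3S)-3-{4-[(tert-butyldimethylsilyl)oxy]-3,5-dimethoxyphenyl}oxiran-2-yl]methanol | OC[C@@H]1O[C@H]1c2cc(OC)c(O[Si](C)(C)C(C)(C)C)c(OC)c2 | intermediate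
5 | 4-fluoro-3-hydroxybenzaldehyde | O=Cc1ccc(F)c(O)c1 | starting material
6 | 4-fluoro-3-{(1R,2S)-1-{4-[(tert-butyldimethylsilyl)oxy]-3,5-dimethoxyphenyl}-2,3-dihydroxypropoxy}benzaldehyde (formed as its potassium 2-alkoxide) | OC[C@H](O)[C@H](Oc1cc(C=O)ccc1F)c1cc(OC)c(O[Si](C)(C)C(C)(C)C)c(OC)c1 | intermediate
7 | (2S,3R)-3-{4-[(tert-butyldimethylsilyl)oxy]-3,5-dimethoxyphenyl}-2-(hydroxymethyl)-2,3-dihydro-1,4-benzodioxine-6-carbaldehyde (cis) | COc1cc([C@H]2Oc3cc(C=O)ccc3O[C@H]2CO)cc(OC)c1O[Si](C)(C)C(C)(C)C | intermediate
8 | (2S,3R)-3-(4-hydroxy-3,5-dimethoxyphenyl)-2-(hydroxymethyl)-2,3-dihydro-1,4-benzodioxine-6-carbaldehyde (cis, present as potassium phenolate) | COc1cc([C@H]2Oc3cc(C=O)ccc3O[C@H]2CO)cc(OC)c1O | intermediate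
9 | 4-{[(2R)-1-(3,5-dimethoxy-4-oxocyclohexa-2,5-dien-1-ylidene)-3-hydroxypropan-2-yl]oxy}-3-hydroxybenzaldehyde (present as potassium phenolate) | COC1=CC(=C[C@H](CO)Oc2ccc(C=O)cc2O)C=C(OC)C1=O | intermediate
10 | (2S,3S)-3-(4-hydroxy-3,5-dimethoxyphenyl)-2-(hydroxymethyl)-2,3-dihydro-1,4-benzodioxine-6-carbaldehyde (trans) | COc1cc([C@@H]2Oc3cc(C=O)ccc3O[C@H]2CO)cc(OC)c1O | intermediate
11 | (E)-3-[(2S,3S)-3-(4-hydroxy-3,5-dimethoxyphenyl)-2-(hydroxymethyl)-2,3-dihydro-1,4-benzodioxin-6-yl]prop-2-enal | COc1cc([C@@H]2Oc3cc(/C=C/C=O)ccc3O[C@H]2CO)cc(OC)c1O | target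

## Step count and risks
Total steps: 4.
Longest linear sequence: 4 (1 → 3 → 4 → 10 → 11); 5 is bought and enters in step 3.

**Most likely to fail, first: step 3 (the proposed new step).**
- Payne rearrangement of 4 could be followed by attack at the terminal carbon.
- The primary alkoxide could close a seven-membered ring, or silyl transfer from the aryl ether could trap the alkoxide before SNAr.
- Quinone methide 9 could lose formaldehyde or a proton to give an enol ether.
- The cis-to-trans equilibration could stay incomplete.

The fallback uses known chemistry only, sets out from 4 and comes back at 10. It replaces SNAr and the fluoride relay by a copper-catalysed O-arylation, and the anionic equilibration by a cationic one, each in a separate operation. Compound 4 is opened at the benzylic carbon with commercial 3-hydroxy-4-iodobenzaldehyde (Cs2CO3, DMF, 70 °C) to give 3-{(1R,2S)-1-{4-[(tert-butyldimethylsilyl)oxy]-3,5-dimethoxyphenyl}-2,3-dihydroxypropoxy}-4-iodobenzaldehyde F1. Cu2O (10 mol %), 1,10-phenanthroline and Cs2CO3 in DMF at 110 °C close the aryl C–O bond with retention at C2 to give the cis silyl ether 7. This is the known ring-opening/Ullmann-type cyclisation of o-iodophenols with epoxides. Bu4NF buffered with AcOH in THF gives 8. CF3CO2H (10 mol %) in CH2Cl2 at rt then equilibrates 8 through the p-hydroxybenzyl cation to the trans aldehyde 10.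

**Second: step 2.** The electron-rich benzylic epoxide may be opened by isopropoxide or tert-butoxide on the Lewis-acidic titanium centre, or lost on silica. The fallback sets out from 3 and comes back at 4. It leaves hydroxyl-directed, metal-templated oxygen transfer for an undirected chiral dioxirane in basic buffer, so that no Lewis acid meets the product. Compound 3 is epoxidised with the unnatural enantiomer of the fructose-derived Shi ketone (30 mol %, accessible from sorbose), KHSO5 (as 2KHSO5·KHSO4·K2SO4) and K2CO3 at pH 10.5 in MeCN/dimethoxymethane/water at 0 °C. The natural ketone gives (R,R)-epoxides from trans-β-substituted styrenes and cinnamyl alcohols, so its enantiomer gives (2S,3S)-4, which is extracted and used crude. New compounds on this path: none F0.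

**Third: step 4.** The product enal can react a second time with the ylide to give the dienal, and the electron-rich aldehyde can be sluggish. The fallback sets out from 10 and comes back at 11. It builds the enal C=C by olefin metathesis instead of carbonyl olefination with a formyl ylide, so over-homologation is impossible. Methylenation of 10 with Ph3P=CH2 (3.3 equiv, from Ph3PCH3Br and KOt-Bu, THF, 0 °C to rt; the extra equivalents cover the two OH groups) gives [(2S,3S)-6-ethenyl-3-(4-hydroxy-3,5-dimethoxyphenyl)-2,3-dihydro-1,4-benzodioxin-2-yl]methanol F2. Cross-metathesis of F2 with crotonaldehyde (5 equiv) and the second-generation Hoveyda–Grubbs catalyst (3 mol %) in CH2Cl2 at 40 °C gives the E-enal 11.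

## Further compounds
F0 | step 2 | none | none
F1 | step 3 | 3-{(1R,2S)-1-{4-[(tert-butyldimethylsilyl)oxy]-3,5-dimethoxyphenyl}-2,3-dihydroxypropoxy}-4-iodobenzaldehyde | OC[C@H](O)[C@H](Oc1cc(C=O)ccc1I)c1cc(OC)c(O[Si](C)(C)C(C)(C)C)c(OC)c1
F2 | step 4 | [(2S,3S)-6-ethenyl-3-(4-hydroxy-3,5-dimethoxyphenyl)-2,3-dihydro-1,4-benzodioxin-2-yl]methanol | COc1cc([C@@H]2Oc3cc(C=C)ccc3O[C@H]2CO)cc(OC)c1O
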